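The route rests on opening the cis-fused α-methylene-γ-butyrolactone (ring O11, C12, C14, C16, C10 with exocyclic C14=C15) into a C10 hydroxyl, a C16 ethynyl group and carbon monoxide. The key step exploits this but-3-yn-1-ol relationship. One palladium-catalysed cyclocarbonylation forms O11–C12 and C12–C14, closes the lactone and creates the methylene on the finished 14-membered carbocycle, so the reactive acrylate appears last. The precursor is the macrocyclic homopropargylic alcohol that already holds the oxolane (C20, O25, C24), the C2 methylene and all seven stereocentres, with O9 and O19 silylated and O11 the only free hydroxyl.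

Key step: step 23

Remark: atom labels C1 to O25 follow the order of the target SMILES and are used for every intermediate.
Remark: the target is read as 6S,8R,10R,16S,18R,20S,24R with a cis ring fusion at C10–C16; precursor 34 and product 36 carry these configurations at every shared centre.
Remark: geranyl acetate (1), lithium (trimethylsilyl)acetylide (4, 0.5 M solution in THF) and the N-propanoyl oxazolidinone (18) are taken as commercial; each saves an operation against geraniol, ethynyltrimethylsilane and propanoyl chloride.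

Step 1
Reactants: 1 geranyl acetate
Product: 3 (2E)-3-methyl-6-oxohex-2-en-1-yl acetate, via 6,7-epoxygeranyl acetate 2 (not isolated)
Conditions: mCPBA, CH2Cl2, 0 °C; then H5IO6, THF/H2O, 0 °C to rt
Reagents that add atoms: 3-chloroperbenzoic acid, OOC(=O)c1cccc(Cl)c1
Why: Prilezhaev epoxidation should pick the electron-rich terminal trisubstituted alkene over the one deactivated by the allylic acetate, and periodic acid then hydrolyses the epoxide and cleaves the glycol (Malaprade cleavage) to the aldehyde carbon that becomes C24.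

Step 2
Reactants: 3 (2E)-3-methyl-6-oxohex-2-en-1-yl acetate; 4 lithium (trimethylsilyl)acetylide
Product: 5 rac-(2E)-6-hydroxy-3-methyl-8-(trimethylsilyl)oct-2-en-7-yn-1-yl acetate
Conditions: 4 (0.5 M in THF), THF, −78 °C; aq NH4Cl
Reagents that add atoms: none
Why: 1,2-addition of the lithium acetylide to the aldehyde is much faster at −78 °C than attack on the acetate, and the racemic carbinol is acceptable because its configuration is erased in step 3.

Step 3
Reactants: 5 rac-propargylic alcohol
Product: 6 (2E)-3-methyl-6-oxo-8-(trimethylsilyl)oct-2-en-7-yn-1-yl acetate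
Conditions: Dess–Martin periodinane, NaHCO3, CH2Cl2, 0 °C to rt
Reagents that add atoms: none
Why: Dess–Martin oxidation of a secondary propargylic alcohol gives the silyl ynone under buffered conditions that leave the acetate and the trisubstituted alkene untouched.

Step 4
Reactants: 6 silyl ynone
Product: 7 (2E,6R)-6-hydroxy-3-methyl-8-(trimethylsilyl)oct-2-en-7-yn-1-yl acetate
Conditions: Ru[(R,R)-TsNCHPhCHPhNH](p-cymene) (cat.), i-PrOH, rt
Reagents that add atoms: none
Why: Noyori asymmetric transfer hydrogenation of an alkynyl ketone, in which the alkyne takes the place of the aryl group of an aryl ketone, should give the R carbinol (C24 of the target) with the R,R catalyst under catalyst control, and the amido complex needs no added base that could touch the acetate.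

Step 5
Reactants: 7 (6R)-propargylic alcohol acetate
Product: 8 (2E,6R)-3-methyloct-2-en-7-yne-1,6-diol
Conditions: K2CO3, MeOH, rt
Reagents that add atoms: none
Why: Carbonate-catalysed methanolysis removes the acetate by transesterification and the alkynyl silane by protodesilylation in one operation, which frees the allylic alcohol needed for the directed epoxidation.

Step 6
Reactants: 8 enyne diol
Product: 10 (1R)-1-[(2S,5R)-5-ethynyl-2-methyloxolan-2-yl]ethane-1,2-diol, via epoxy diol 9 (not isolated)
Conditions: Ti(OiPr)4, D-(−)-diethyl tartrate, t-BuOOH, 4 Å MS, CH2Cl2, −20 °C; then CSA (cat.), 0 °C to rt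
Reagents that add atoms: tert-butyl hydroperoxide, CC(C)(C)OO
Why: Sharpless asymmetric epoxidation of the E-trisubstituted allylic alcohol with the D-tartrate should give the (2R,3R)-epoxide as it does for geraniol, and acid then triggers 5-exo-tet opening at the tertiary carbon by the C24 hydroxyl with inversion, which sets C20 (S), leaves the former epoxide oxygen as the C18 (R) hydroxyl and puts C18 and the ethynyl group cis on the oxolane.

Step 7
Reactants: 10 ethynyl oxolane diol
Product: 12 (1R)-1-[(2S,5R)-5-(1-bromoethenyl)-2-methyloxolan-2-yl]ethane-1,2-diol, via alkenylstannane 11 (not isolated)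
Conditions: Bu3SnH, Mo(CO)3(CNt-Bu)3 (cat.), hydroquinone, THF, 55 °C; then Br2, CH2Cl2, −78 °C
Reagents that add atoms: bromine, BrBr
Why: Molybdenum-catalysed hydrostannation of a terminal alkyne that carries a propargylic oxygen places tin on the internal carbon, and bromodestannylation at the same carbon then gives the 2-bromoalk-1-ene (C2, C1) without touching a stereocentre.

Step 8
Reactants: 12 bromoalkene diol
Product: 14 (2S,5R)-5-(1-bromoethenyl)-2-methyl-2-[(2R)-oxiran-2-yl]oxolane, via primary tosylate 13 (not isolated)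
Conditions: NaH, 1-tosylimidazole, THF, 0 °C to rt
Reagents that add atoms: none
Why: Selective sulfonylation of the primary alkoxide followed by intramolecular Williamson displacement by the C18 alkoxide closes the terminal epoxide, and C18 keeps its configuration because its C–O bond is not broken.

Step 9
Reactants: 14 terminal epoxide; 4 lithium (trimethylsilyl)acetylide
Product: 15 (1R)-1-[(2S,5R)-5-(1-bromoethenyl)-2-methyloxolan-2-yl]-4-(trimethylsilyl)but-3-yn-1-ol
Conditions: 4 (0.5 M in THF), BF3·OEt2, THF, −78 °C; then 14, −78 °C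
Reagents that add atoms: none
Why: Yamaguchi alkynylation opens the BF3-activated terminal epoxide by SN2 attack at the CH2 carbon (C17), which forms C16–C17 and releases the C18 hydroxyl unchanged while the vinyl bromide is inert to the acetylide.

Step 10
Reactants: 15 homopropargylic alcohol
Product: 16 C18 tert-butyldimethylsilyl ether of 15
Conditions: TBSOTf, 2,6-lutidine, CH2Cl2, 0 °C
Reagents that add atoms: tert-butyldimethylsilyl trifluoromethanesulfonate, CC(C)(C)[Si](C)(C)OS(=O)(=O)C(F)(F)F
Why: Silylation with the silyl triflate is chosen because the C18 hydroxyl sits next to the quaternary C20, and it installs the ether that stays on O19 until the last step.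

Step 11
Reactants: 16 silyl ether with silylalkyne
Product: 17 (2S,5R)-5-(1-bromoethenyl)-2-[(1R)-1-(tert-butyldimethylsilyloxy)but-3-yn-1-yl]-2-methyloxolane
Conditions: K2CO3, MeOH, rt
Reagents that add atoms: none
Why: Protodesilylation of the alkynylsilane by methoxide frees the terminal alkyne (C10–H) while the secondary silyl ether and the vinyl bromide are stable.

Step 12
Reactants: 18 (4R)-4-benzyl-3-propanoyl-1,3-oxazolidin-2-one; 19 allyl bromide
Product: 21 (4R)-4-benzyl-3-[(2S)-2-methylpent-4-enoyl]-1,3-oxazolidin-2-one, via sodium Z-enolate 20 (not isolated)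
Conditions: NaN(SiMe3)2, THF, −78 °C; then 19, −78 to −45 °C
Reagents that add atoms: none
Why: Evans alkylation, in which the chelated Z-enolate is attacked by allyl bromide on the face opposite the benzyl group, should give the 2S product (C6 of the target) from the R auxiliary.

Step 13
Reactants: 21 alkylated imide
Product: 22 (2S)-N-methoxy-N,2-dimethylpent-4-enamide
Conditions: MeNH(OMe)·HCl, AlMe3, CH2Cl2, −15 °C to rt
Reagents that add atoms: N,O-dimethylhydroxylamine hydrochloride, CNOC.Cl
Why: Aluminium amide transamination (Weinreb amidation) cleaves the exocyclic acyl group of the imide without enolisation, so C6 is kept and the auxiliary is recovered.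

Step 14
Reactants: 17 terminal alkyne; 22 Weinreb amide
Product: 24 ynone with C8 ketone and C10≡C16 alkyne (6S,18R,20S,24R), via bromomagnesium acetylide 23 (not isolated)
Conditions: 17, EtMgBr, THF, 0 °C to rt; then 22, 0 °C to rt; aq NH4Cl
Reagents that add atoms: none
Why: Acylation of an alkynyl Grignard reagent by a Weinreb amide stops at the ketone because the chelated tetrahedral adduct survives until the quench, and ethylmagnesium bromide deprotonates the alkyne without exchanging the vinyl bromide, so the C8–C10 bond forms with C6 intact.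

Step 15
Reactants: 24 ynone
Product: 25 (8S)-propargylic alcohol
Conditions: Ru[(S,S)-TsNCHPhCHPhNH](p-cymene) (cat.), i-PrOH, rt
Reagents that add atoms: none
Why: Noyori asymmetric transfer hydrogenation under catalyst control should give the 8S carbinol, the epimer that is matched in the epoxidation of step 17, under base-free conditions that do not epimerise C6 or reduce the alkenes and the vinyl bromide.

Step 16
Reactants: 25 (8S)-propargylic alcohol
Product: 26 (8S,10E)-allylic alcohol
Conditions: NaAlH2(OCH2CH2OMe)2, THF, 0 °C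
Reagents that add atoms: none
Why: Hydroxyl-directed trans-hydroalumination of the propargylic alcohol followed by protonolysis gives only the E alkene (C10=C16), at a temperature at which the vinyl bromide, the terminal alkene and the silyl ether should not be reduced.

Step 17
Reactants: 26 (8S,10E)-allylic alcohol
Product: 27 erythro epoxy alcohol, (8S)-hydroxy-(10S,16S)-10,16-epoxide
Conditions: Ti(OiPr)4, L-(+)-diisopropyl tartrate, t-BuOOH, 4 Å MS, CH2Cl2, −20 °C
Reagents that add atoms: tert-butyl hydroperoxide, CC(C)(C)OO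
Why: Sharpless epoxidation of a secondary E-allylic alcohol is matched when the S carbinol meets the L-tartrate, which delivers oxygen to the face that gives the erythro (8S,10S,16S)-epoxy alcohol, and the titanium peroxide does not epoxidise the isolated alkenes.

Step 18
Reactants: 27 erythro epoxy alcohol
Product: 29 threo epoxy alcohol, (8R)-hydroxy-(10S,16S)-10,16-epoxide, via 4-nitrobenzoate 28 (not isolated)
Conditions: PPh3, DIAD, 4-nitrobenzoic acid, THF, 0 °C to rt; then K2CO3, MeOH, 0 °C
Reagents that add atoms: 4-nitrobenzoic acid, OC(=O)c1ccc(cc1)[N+](=O)[O-]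
Why: Mitsunobu esterification inverts C8 by SN2 displacement of the oxyphosphonium group (8S to 8R), and cold methanolysis of the activated ester then frees the threo epoxy alcohol without Payne rearrangement.

Step 19
Reactants: 29 threo epoxy alcohol
Product: 30 8,18-bis(tert-butyldimethylsilyl) ether of 29
Conditions: TBSOTf, 2,6-lutidine, CH2Cl2, −78 °C
Reagents that add atoms: tert-butyldimethylsilyl trifluoromethanesulfonate, CC(C)(C)[Si](C)(C)OS(=O)(=O)C(F)(F)F
Why: Low-temperature silylation with the triflate protects the hindered C8 hydroxyl without opening the epoxide, so that O9 is blocked before O11 is set free in the next step.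

Step 20
Reactants: 30 epoxy bis(silyl) ether; 4 lithium (trimethylsilyl)acetylide
Product: 31 seco alcohol with (8R)-silyloxy, (10R)-hydroxy and (16S)-(trimethylsilyl)ethynyl groups
Conditions: 4 (0.5 M in THF), BF3·OEt2, THF, −78 °C; then 30, −78 to −40 °C
Reagents that add atoms: none
Why: Yamaguchi alkynylation opens the trans-epoxide by SN2 attack with inversion at C16, the carbon remote from the silyloxy group, because C10 is deactivated inductively by O9 and shielded by the C8 silyl ether and the C6 branch, which sets C16 (S), frees the C10 (R) hydroxyl and gives the anti C10/C16 relationship of the cis-fused lactone.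

Step 21
Reactants: 31 seco alcohol
Product: 33 14-membered carbocycle closed at C2–C3 with the C2=C1 methylene and the (trimethylsilyl)ethynyl group on C16, via B-alkyl-9-BBN 32 (not isolated)
Conditions: 9-BBN, THF, rt; then slow addition to Pd(dppf)Cl2, AsPh3, Cs2CO3, DMF/THF/H2O, rt (about 2 mM)
Reagents that add atoms: none
Why: Intramolecular B-alkyl Suzuki–Miyaura coupling, in which 9-BBN hydroborates only the monosubstituted C3=C4 alkene at its terminus and the primary alkylborane is transferred to the alkenylpalladium bromide formed at C2, closes the 14-membered carbocycle with the exocyclic methylene already in place.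

Step 22
Reactants: 33 macrocyclic silylalkyne
Product: 34 macrocyclic homopropargylic alcohol (ethynyl on C16, hydroxyl on C10, O9 and O19 silylated)
Conditions: K2CO3, MeOH, 0 °C to rt
Reagents that add atoms: none
Why: Protodesilylation of the alkynylsilane gives the terminal ethynyl group, and the conditions are kept cold and brief so that the C8 silyl ether does not migrate to the neighbouring C10 hydroxyl.

Step 23
Reactants: 34 macrocyclic homopropargylic alcohol; 35 carbon monoxide
Product: 36 uprolide D 9,19-bis(tert-butyldimethylsilyl) ether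
Conditions: PdCl2 (cat.), SnCl2 (cat.), PPh3, CO (7 atm), MeCN, 70 °C
Reagents that add atoms: none
Why: Divalent palladium binds carbon monoxide and the C10 hydroxyl to form an alkoxycarbonylpalladium species, which adds syn across the C14≡C15 triple bond so that C12 bonds to C14 and palladium ends on C15; protonolysis of that alkenyl–palladium bond by the acid released in the first stage gives the methylene and returns the catalyst. The closest known reaction type is the palladium-catalysed cyclocarbonylation of but-3-yn-1-ols to α-methylene-γ-butyrolactones, applied here to a macrocyclic substrate. The lactone ring (O11, C12, C14, C16, C10) closes in a 5-exo-dig mode through the intramolecular acylpalladation. No stereocentre is created and none is touched, since neither the C10–O11 bond nor any bond at C16 is broken, so the cis ring fusion set in step 20 is carried over. The step needs reaction at a single hydroxyl and exo closure: O9 and O19 are silylated, O11 is the only free hydroxyl and its tether to the alkyne allows only the five-membered closure, and the 1,1-disubstituted C2=C1 alkene is a poor ligand that should be left alone.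

Step 24
Reactants: 36 uprolide D bis(silyl) ether
Product: 37 uprolide D
Conditions: HF·pyridine, pyridine, THF, 0 °C to rt
Reagents that add atoms: none
Why: Fluoride-mediated cleavage of the two secondary silyl ethers under buffered acidic conditions avoids the basic conditions that could add to the α-methylene lactone or move the lactone from O11 to O9.

Compound list
1 | geranyl acetate, (2E)-3,7-dimethylocta-2,6-dien-1-yl acetate | CC(=O)OC/C=C(\C)CCC=C(C)C | starting material
2 | 6,7-epoxygeranyl acetate (racemic epoxide) | CC(=O)OC/C=C(\C)CCC1OC1(C)C | intermediate (not isolated)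
3 | (2E)-3-methyl-6-oxohex-2-en-1-yl acetate | CC(=O)OC/C=C(\C)CCC=O | intermediate
4 | lithium (trimethylsilyl)acetylide (0.5 M solution in THF) | [Li]C#C[Si](C)(C)C | starting material
5 | rac-(2E)-6-hydroxy-3-methyl-8-(trimethylsilyl)oct-2-en-7-yn-1-yl acetate | CC(=O)OC/C=C(\C)CCC(O)C#C[Si](C)(C)C | intermediate
6 | (2E)-3-methyl-6-oxo-8-(trimethylsilyl)oct-2-en-7-yn-1-yl acetate | CC(=O)OC/C=C(\C)CCC(=O)C#C[Si](C)(C)C | intermediate
7 | (2E,6R)-6-hydroxy-3-methyl-8-(trimethylsilyl)oct-2-en-7-yn-1-yl acetate | CC(=O)OC/C=C(\C)CC[C@@H](O)C#C[Si](C)(C)C | intermediate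
8 | (2E,6R)-3-methyloct-2-en-7-yne-1,6-diol | OC/C=C(\C)CC[C@@H](O)C#C | intermediate
9 | (3R)-5-[(2R,3R)-3-(hydroxymethyl)-2-methyloxiran-2-yl]pent-1-yn-3-ol | OC[C@H]1O[C@]1(C)CC[C@@H](O)C#C | intermediate (not isolated)
10 | (1R)-1-[(2S,5R)-5-ethynyl-2-methyloxolan-2-yl]ethane-1,2-diol | OC[C@@H](O)[C@]1(C)CC[C@H](C#C)O1 | intermediate
11 | (1R)-1-{(2S,5R)-2-methyl-5-[1-(tributylstannyl)ethenyl]oxolan-2-yl}ethane-1,2-diol | OC[C@@H](O)[C@]1(C)CC[C@H](C(=C)[Sn](CCCC)(CCCC)CCCC)O1 | intermediate (not isolated)
12 | (1R)-1-[(2S,5R)-5-(1-bromoethenyl)-2-methyloxolan-2-yl]ethane-1,2-diol | OC[C@@H](O)[C@]1(C)CC[C@H](C(Br)=C)O1 | intermediate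
13 | (2R)-2-[(2S,5R)-5-(1-bromoethenyl)-2-methyloxolan-2-yl]-2-hydroxyethyl 4-methylbenzenesulfonate | Cc1ccc(cc1)S(=O)(=O)OC[C@@H](O)[C@]2(C)CC[C@H](C(Br)=C)O2 | intermediate (not isolated)
14 | (2S,5R)-5-(1-bromoethenyl)-2-methyl-2-[(2R)-oxiran-2-yl]oxolane | C1O[C@H]1[C@]2(C)CC[C@H](C(Br)=C)O2 | intermediate
15 | (1R)-1-[(2S,5R)-5-(1-bromoethenyl)-2-methyloxolan-2-yl]-4-(trimethylsilyl)but-3-yn-1-ol | C[Si](C)(C)C#CC[C@@H](O)[C@]1(C)CC[C@H](C(Br)=C)O1 | intermediate
16 | tert-butyldimethylsilyl ether of 15 (O19) | C[Si](C)(C)C#CC[C@@H](O[Si](C)(C)C(C)(C)C)[C@]1(C)CC[C@H](C(Br)=C)O1 | intermediate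
17 | (2S,5R)-5-(1-bromoethenyl)-2-[(1R)-1-(tert-butyldimethylsilyloxy)but-3-yn-1-yl]-2-methyloxolane | C#CC[C@@H](O[Si](C)(C)C(C)(C)C)[C@]1(C)CC[C@H](C(Br)=C)O1 | intermediate
18 | (4R)-4-benzyl-3-propanoyl-1,3-oxazolidin-2-one | CCC(=O)N1[C@H](Cc2ccccc2)COC1=O | starting material
19 | allyl bromide | C=CCBr | starting material
20 | sodium Z-enolate of 18 | C/C=C(\[O-])N1[C@H](Cc2ccccc2)COC1=O.[Na+] | intermediate (not isolated)
21 | (4R)-4-benzyl-3-[(2S)-2-methylpent-4-enoyl]-1,3-oxazolidin-2-one | C=CC[C@H](C)C(=O)N1[C@H](Cc2ccccc2)COC1=O | intermediate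
22 | (2S)-N-methoxy-N,2-dimethylpent-4-enamide | C=CC[C@H](C)C(=O)N(C)OC | intermediate
23 | bromomagnesium acetylide of 17 | Br[Mg]C#CC[C@@H](O[Si](C)(C)C(C)(C)C)[C@]1(C)CC[C@H](C(Br)=C)O1 | intermediate (not isolated)
24 | ynone: C3=C4 alkene, (6S)-methyl, C8 ketone, C10≡C16 alkyne, (18R)-silyloxy, (20S,24R)-oxolane with 1-bromoethenyl (C2, C1) on C24 | C=CC[C@H](C)C(=O)C#CC[C@@H](O[Si](C)(C)C(C)(C)C)[C@]1(C)CC[C@H](C(Br)=C)O1 | intermediate
25 | (8S)-propargylic alcohol from 24 | C=CC[C@H](C)[C@H](O)C#CC[C@@H](O[Si](C)(C)C(C)(C)C)[C@]1(C)CC[C@H](C(Br)=C)O1 | intermediate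
26 | (8S,10E)-allylic alcohol | C=CC[C@H](C)[C@H](O)/C=C/C[C@@H](O[Si](C)(C)C(C)(C)C)[C@]1(C)CC[C@H](C(Br)=C)O1 | intermediate
27 | erythro epoxy alcohol, (8S)-hydroxy-(10S,16S)-10,16-epoxide | C=CC[C@H](C)[C@H](O)[C@@H]1O[C@H]1C[C@@H](O[Si](C)(C)C(C)(C)C)[C@]2(C)CC[C@H](C(Br)=C)O2 | intermediate
28 | 4-nitrobenzoate of the C8 epimer of 27 (epoxide unchanged) | C=CC[C@H](C)[C@@H](OC(=O)c1ccc(cc1)[N+](=O)[O-])[C@@H]2O[C@H]2C[C@@H](O[Si](C)(C)C(C)(C)C)[C@]3(C)CC[C@H](C(Br)=C)O3 | intermediate (not isolated)
29 | threo epoxy alcohol, (8R)-hydroxy-(10S,16S)-10,16-epoxide | C=CC[C@H](C)[C@@H](O)[C@@H]1O[C@H]1C[C@@H](O[Si](C)(C)C(C)(C)C)[C@]2(C)CC[C@H](C(Br)=C)O2 | intermediate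
30 | 8,18-bis(tert-butyldimethylsilyl) ether of 29 | C=CC[C@H](C)[C@@H](O[Si](C)(C)C(C)(C)C)[C@@H]1O[C@H]1C[C@@H](O[Si](C)(C)C(C)(C)C)[C@]2(C)CC[C@H](C(Br)=C)O2 | intermediate
31 | seco alcohol: (8R)-silyloxy, (10R)-hydroxy, (16S)-(trimethylsilyl)ethynyl, (18R)-silyloxy, C3=C4 alkene, 1-bromoethenyl on C24 | C=CC[C@H](C)[C@@H](O[Si](C)(C)C(C)(C)C)[C@H](O)[C@H](C#C[Si](C)(C)C)C[C@@H](O[Si](C)(C)C(C)(C)C)[C@]1(C)CC[C@H](C(Br)=C)O1 | intermediate
32 | B-alkyl-9-BBN from 31 (boron on C3) | C1CCC2CCCC1B2CCC[C@H](C)[C@@H](O[Si](C)(C)C(C)(C)C)[C@H](O)[C@H](C#C[Si](C)(C)C)C[C@@H](O[Si](C)(C)C(C)(C)C)[C@]3(C)CC[C@H](C(Br)=C)O3 | intermediate (not isolated)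
33 | macrocycle closed at C2–C3 with C2=C1 methylene and (trimethylsilyl)ethynyl on C16 | C=C1CCC[C@H](C)[C@@H](O[Si](C)(C)C(C)(C)C)[C@H](O)[C@H](C#C[Si](C)(C)C)C[C@@H](O[Si](C)(C)C(C)(C)C)[C@]2(C)CC[C@H]1O2 | intermediate
34 | macrocyclic homopropargylic alcohol (C10 hydroxyl, C16 ethynyl, O9 and O19 silylated) | C=C1CCC[C@H](C)[C@@H](O[Si](C)(C)C(C)(C)C)[C@H](O)[C@H](C#C)C[C@@H](O[Si](C)(C)C(C)(C)C)[C@]2(C)CC[C@H]1O2 | intermediate
35 | carbon monoxide | [C-]#[O+] | starting material
36 | uprolide D 9,19-bis(tert-butyldimethylsilyl) ether | C=C1CCC[C@H](C)[C@@H](O[Si](C)(C)C(C)(C)C)[C@@H]2OC(=O)C(=C)[C@@H]2C[C@@H](O[Si](C)(C)C(C)(C)C)[C@]2(C)CC[C@H]1O2 | intermediate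
37 | uprolide D | C=C1CCC[C@H](C)[C@@H](O)[C@@H]2OC(=O)C(=C)[C@@H]2C[C@@H](O)[C@]2(C)CC[C@H]1O2 | target

Total step count: 24. Longest linear sequence: 22 steps (steps 1 to 11 and 14 to 24); steps 12 and 13 make the side fragment 22.

Steps most likely to fail

Step 23 (key step). Formation of the alkoxycarbonylpalladium species at the hindered C10 hydroxyl may be slow. Hydrochlorination of the alkyne or palladium hydride migration of the C2=C1 double bond into the ring could then compete, and the acid of the cycle could loosen the silyl ethers. Fallback, from 34 back to 36: the carbonyl carbon is brought in through a vinyl iodide instead of the alkyne. Markovnikov hydrosilylation of the ethynyl group (Et3SiH, [Cp*Ru(MeCN)3]PF6, CH2Cl2, 0 °C) should give the 1-(triethylsilyl)ethenyl alcohol F1. Iododesilylation (NIS, MeCN, 0 °C) should give the 1-iodoethenyl alcohol F2. Carbonylative lactonisation (Pd(PPh3)4, CO 1 atm, K2CO3, THF, 50 °C) then closes the ring by oxidative addition of zerovalent palladium into the C14–I bond, CO insertion and capture of the acylpalladium by O11, which gives 36.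

Step 21. Intermolecular coupling or protodeboration may outrun closure of the 14-membered ring. The hydroboration may also be unclean, because the free C10 hydroxyl consumes borane and the silylalkyne can be hydroborated. Fallback, from 30 back to 33: ring closure and alkynylation change places. Epoxide 30, which has neither a free hydroxyl nor an alkyne, is hydroborated with 9-BBN to the B-alkyl-9-BBN F3 and cyclised under the same palladium conditions to the macrocyclic 10,16-epoxide F4. The epoxide is then opened on the ring at C16 with lithium (trimethylsilyl)acetylide 4 and BF3·OEt2, which gives 33.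

Step 7. Tin may add to the terminal carbon as well as to the internal one, or the free diol may slow the molybdenum catalyst, so that bromination would give a mixture of bromoalkenes. Fallback, from 10 back to 12: haloboration replaces hydrostannation. The diol is silylated (TBSOTf, 2,6-lutidine) to the bis(silyl) ether F5. B-Bromo-9-BBN (CH2Cl2, 0 °C) adds bromine to the internal and boron to the terminal alkyne carbon to give the bromoalkenylborane F6, which acetic acid protodeborates to the 1-bromoethenyl bis(silyl) ether F7. HF·pyridine in THF, which cannot dehydrobrominate the bromoalkene, then frees diol 12.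

Further compounds
F1 | step 23 | macrocyclic C10 alcohol with a 1-(triethylsilyl)ethenyl group on C16 | C=C1CCC[C@H](C)[C@@H](O[Si](C)(C)C(C)(C)C)[C@H](O)[C@H](C(=C)[Si](CC)(CC)CC)C[C@@H](O[Si](C)(C)C(C)(C)C)[C@]2(C)CC[C@H]1O2
F2 | step 23 | macrocyclic C10 alcohol with a 1-iodoethenyl group on C16 | C=C1CCC[C@H](C)[C@@H](O[Si](C)(C)C(C)(C)C)[C@H](O)[C@H](C(I)=C)C[C@@H](O[Si](C)(C)C(C)(C)C)[C@]2(C)CC[C@H]1O2
F3 | step 21 | B-alkyl-9-BBN from hydroboration of 30 at C3 | C1CCC2CCCC1B2CCC[C@H](C)[C@@H](O[Si](C)(C)C(C)(C)C)[C@@H]4O[C@H]4C[C@@H](O[Si](C)(C)C(C)(C)C)[C@]3(C)CC[C@H](C(Br)=C)O3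
F4 | step 21 | macrocyclic 10,16-epoxide 8,18-bis(silyl) ether | C=C1CCC[C@H](C)[C@@H](O[Si](C)(C)C(C)(C)C)[C@@H]3O[C@H]3C[C@@H](O[Si](C)(C)C(C)(C)C)[C@]2(C)CC[C@H]1O2
F5 | step 7 | bis(tert-butyldimethylsilyl) ether of 10 | CC(C)(C)[Si](C)(C)OC[C@@H](O[Si](C)(C)C(C)(C)C)[C@]1(C)CC[C@H](C#C)O1
F6 | step 7 | (Z)-2-bromoalkenyl-9-BBN from bromoboration of F5 | CC(C)(C)[Si](C)(C)OC[C@@H](O[Si](C)(C)C(C)(C)C)[C@]1(C)CC[C@H](/C(Br)=C/B2C3CCCC2CCC3)O1
F7 | step 7 | bis(tert-butyldimethylsilyl) ether of 12 | CC(C)(C)[Si](C)(C)OC[C@@H](O[Si](C)(C)C(C)(C)C)[C@]1(C)CC[C@H](C(Br)=C)O1
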